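**Plan**

1. Numbering and faces: eremophilane numbering (ring A = C1–C5 and C10; ring B = C5–C10; methyls C15 on C4 and C14 on C5; isopropenyl C11–C13 on C7); β is the face of the C5 methyl, α that of H-10.
2. Cuts: the two ester C–O bonds of the side chain (its Z alkenes from alkynes); C11=C12 and C11–C13 of the isopropenyl group (from a C7 carboxyl); C4–C15; then C9–C10 and C4–C5 together; in the open chain C1–C2 and C7–C8.
3. Enabling feature: ring B carries its C9 carbinol next to the ring-fusion carbon C10, and ring A carries the C3 oxygen one carbon (C4) away from the methyl-bearing quaternary C5. An open chain with a C9 aldehyde, an E C5=C10 alkene and a C3-keto/C4-ester unit can therefore fold chair–chair into the trans-fused 5β-methyl/10α-H decalin.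
4. Forward order: geranyl acetate supplies C1, C10, C5, C14, C6, C7 and C11 with the E alkene in place; an aldol adds C8–C9 and an acetoacetate dianion adds C2–C4; SnCl4 then closes ring B and ring A in one flask; C15, the isopropenyl group and the side chain follow, and the two alkynes are reduced to Z last.
5. Stereochemistry: C7/C8 from an (R)-oxazolidinone syn-aldol; C9, C10 and C5 from the chelated chair–chair closure with the C7 ester equatorial; C4 by axial protonation anti to the C5 methyl; C3 by dissolving-metal reduction to the equatorial alcohol; the side-chain carbinol from (S)-pent-1-yn-3-ol; both Z alkenes from syn semi-hydrogenation.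

Key step: step 10

Remark: C15 is added after the ring closure so that the terminating β-keto ester is unsubstituted at C4; dimethoxyacetaldehyde is used as the anhydrous monomer (dried and distilled from the commercial aqueous solution), and (S)-pent-1-yn-3-ol is taken as available in enantiopure form.

**Route**

Step 1
Reactants: 1 geranyl acetate [(E)-3,7-dimethylocta-2,6-dien-1-yl acetate]
Product: 3 (E)-6-acetoxy-4-methylhex-4-enal, via ozonide 2 (not isolated)
Conditions: O3 (1.0 equiv), CH2Cl2, −78 °C; then Me2S, −78 °C → rt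
Reagents that add atoms: ozone, [O-][O+]=O
Why: Ozonolysis with one equivalent of ozone should cleave the electron-rich 6,7-alkene much faster than the 2,3-alkene, which is deactivated by the allylic acetate, so the E alkene that becomes C5=C10 is carried over intact.

Step 2
Reactants: 3 (E)-6-acetoxy-4-methylhex-4-enal
Product: 4 (E)-6-acetoxy-4-methylhex-4-enoic acid
Conditions: NaClO2, NaH2PO4, 2-methylbut-2-ene, t-BuOH/H2O, 0 °C → rt
Reagents that add atoms: sodium chlorite, [Na+].[O-]Cl=O
Why: Pinnick oxidation converts the aldehyde into the acid under buffered conditions in which the scavenger alkene intercepts HOCl and so protects the trisubstituted alkene.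

Step 3
Reactants: 4 (E)-6-acetoxy-4-methylhex-4-enoic acid; 5 (R)-4-benzyloxazolidin-2-one
Product: 7 (R)-4-benzyl-3-[(E)-6-acetoxy-4-methylhex-4-enoyl]oxazolidin-2-one, via mixed pivalic anhydride 6 (not isolated)
Conditions: PivCl, Et3N, THF, −20 °C; then 5, LiCl, −20 °C → rt
Reagents that add atoms: none
Why: N-Acylation of the oxazolidinone through the mixed pivalic anhydride under LiCl/Et3N conditions is the standard mild route to Evans imides and leaves the allylic acetate untouched.

Step 4
Reactants: 7 (R)-4-benzyl-3-[(E)-6-acetoxy-4-methylhex-4-enoyl]oxazolidin-2-one; 8 2,2-dimethoxyacetaldehyde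
Product: 10 (R)-3-[(2R,4E)-6-acetoxy-2-[(1R)-1-hydroxy-2,2-dimethoxyethyl]-4-methylhex-4-enoyl]-4-benzyloxazolidin-2-one, via dibutylboron Z-enolate 9 (not isolated)
Conditions: Bu2BOTf, Et3N, CH2Cl2, −78 → 0 °C; 8, −78 → 0 °C; then pH 7 buffer, MeOH, H2O2, 0 °C
Reagents that add atoms: none
Why: Evans syn-aldol reaction, in which the boron Z-enolate reacts through a Zimmerman–Traxler chair on the enolate face opposite the benzyl group of the (R)-auxiliary, should set C7 and C8 as the R,R syn pair.

Step 5
Reactants: 10 the syn-aldol adduct (C8 hydroxyl free)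
Product: 11 (R)-3-[(2R,4E)-6-acetoxy-2-[(1R)-1-(benzyloxy)-2,2-dimethoxyethyl]-4-methylhex-4-enoyl]-4-benzyloxazolidin-2-one
Conditions: 2-benzyloxy-1-methylpyridinium triflate, MgO, PhCF3, 83 °C
Reagents that add atoms: 2-benzyloxy-1-methylpyridinium triflate, C[n+]1ccccc1OCc1ccccc1.[O-]S(=O)(=O)C(F)(F)F
Why: O-Benzylation by thermal benzyl transfer from the neutral pyridinium salt, buffered by MgO, avoids both the base that would cause retro-aldol or β-elimination and the acid that would ionise the acetal.

Step 6
Reactants: 11 the C8 benzyl ether imide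
Product: 12 allyl (2R,4E)-2-[(1R)-1-(benzyloxy)-2,2-dimethoxyethyl]-6-hydroxy-4-methylhex-4-enoate
Conditions: allyl alcohol, n-BuLi (gives LiOCH2CH=CH2, 3 equiv), THF, −20 → 0 °C; aq. NH4Cl
Reagents that add atoms: allyl alcohol, C=CCO
Why: Alkoxide transesterification of the imide (the allyl counterpart of the LiOBn cleavage of Evans imides) attacks the exocyclic carbonyl and in the same operation removes the allylic acetate by ester exchange.

Step 7
Reactants: 12 the C1 allylic alcohol
Product: 13 allyl (2R,4E)-2-[(1R)-1-(benzyloxy)-2,2-dimethoxyethyl]-6-bromo-4-methylhex-4-enoate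
Conditions: CBr4, PPh3, 2,6-lutidine, CH2Cl2, −20 → 0 °C
Reagents that add atoms: carbon tetrabromide, BrC(Br)(Br)Br
Why: Appel bromination converts the primary allylic alcohol into the bromide by SN2 displacement of the oxyphosphonium group under buffered, neutral conditions that spare the acetal and the esters.

Step 8
Reactants: 13 the C1 allylic bromide; 14 allyl acetoacetate (allyl 3-oxobutanoate)
Product: 16 diallyl (2R,4E)-2-[(1R)-1-(benzyloxy)-2,2-dimethoxyethyl]-4-methyl-8-oxodec-4-enedioate, via acetoacetate dianion 15 (not isolated)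
Conditions: 14, NaH, THF, 0 °C; n-BuLi, 0 °C; then 13, −78 → −20 °C; aq. NH4Cl
Reagents that add atoms: none
Why: Weiler dianion alkylation, in which the γ-carbanion of the acetoacetate dianion displaces the primary allylic bromide in an SN2 sense at low temperature faster than it can deprotonate the β-benzyloxy ester, forms C1–C2.

Step 9
Reactants: 16 the dimethyl acetal β-keto ester
Product: 17 diallyl (2R,4E)-2-[(1R)-1-(benzyloxy)-2-oxoethyl]-4-methyl-8-oxodec-4-enedioate (the cyclisation precursor: C9 aldehyde, C8 OBn, C7 allyl ester, E C5=C10, C3 keto/C4 allyl ester)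
Conditions: TFA/H2O (9:1), CH2Cl2, 0 °C
Reagents that add atoms: water, O
Why: Acid-catalysed acetal hydrolysis in an aqueous two-phase medium should free the α-benzyloxy aldehyde, since water captures the oxocarbenium ion far faster than the remote alkene can.

Step 10
Reactants: 17 the acyclic aldehyde β-keto ester
Product: 19 diallyl 8α-benzyloxy-9α-hydroxy-5β-methyl-3-oxo-trans-decalin-4β,7α-dicarboxylate (10α-H), via C5 tertiary carbocation 18 (not isolated)
Conditions: SnCl4 (2.2 equiv), 2,6-di-tert-butyl-4-methylpyridine (0.2 equiv), CH2Cl2 (0.005 M), −78 → −40 °C; aq. NaHCO3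
Reagents that add atoms: none
Why: Proposed new method: SnCl4 chelates the C9 aldehyde with the C8 benzyloxy oxygen, C10 of the E C5=C10 alkene adds to C9, and the tertiary C5 cation 18 is captured at C4 by the SnCl4-bound enol of the β-keto ester, whose proton ends on the C9 oxygen, so the net change is an isomerisation. The closest known reaction types are the Lewis-acid-promoted Prins-type cyclisation of δ,ε-unsaturated aldehydes and the SnCl4-mediated cyclisation of olefinic β-keto esters, each established alone but not joined in one cascade or run on an α-alkoxy aldehyde. Ring B closes 6-endo with respect to the alkene (6-exo with respect to the C=O, whose oxygen stays outside the ring), and ring A closes 6-endo with respect to the enol, both through chair transition states. C9 is controlled by the chelate, which keeps the carbonyl oxygen gauche to the axial C8 benzyloxy group and hence equatorial (9α-OH); C10 and C5 are controlled by the E alkene geometry together with antiperiplanar addition in the chair–chair fold (10α-H, 5β-methyl, trans fusion); their absolute sense is controlled by the C7 ester, which takes the equatorial position of the ring-B chair; C4 is controlled by the chelated enol geometry, which places its ester equatorial, and it remains epimerisable. The step needs attack through C10 and not C5, C-alkylation and not O-alkylation or proton loss, and initiation at the aldehyde and not by protonation of the alkene: the C14 methyl makes C5 the only cation-stabilising terminus, enol-ether formation is reversible under SnCl4 whereas C–C bond formation is not, and the chelated aldehyde reacts at −78 °C, where the buffered medium does not protonate the alkene.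

Step 11
Reactants: 19 the bicyclic β-keto ester
Product: 20 diallyl 8α-benzyloxy-9α-hydroxy-4α,5β-dimethyl-3-oxo-trans-decalin-4β,7α-dicarboxylate (10α-H)
Conditions: MeI, K2CO3, acetone, rt
Reagents that add atoms: iodomethane, CI
Why: C-Alkylation of the β-keto ester enolate with the small electrophile MeI installs C15, entering axially on the α face anti to the C5 methyl, and the C4 configuration so formed is erased in the next step.

Step 12
Reactants: 20 the C4-methylated bis(allyl ester)
Product: 22 8α-benzyloxy-9α-hydroxy-4β,5β-dimethyl-3-oxo-trans-decalin-7α-carboxylic acid (10α-H), via β-keto diacid 21 (not isolated)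
Conditions: Pd(PPh3)4 (5 mol %), HCO2H, Et3N, THF, rt → 40 °C
Reagents that add atoms: none
Why: Tsuji deallylation with zerovalent palladium and formate removes both allyl groups, the β-keto acid decarboxylates, and the enol is protonated axially from the α face opposite the C5 methyl, which should leave the C4 methyl equatorial (β), also the more stable arrangement.

Step 13
Reactants: 22 the keto acid benzyl ether
Product: 23 3α,8α,9α-trihydroxy-4β,5β-dimethyl-trans-decalin-7α-carboxylic acid (10α-H)
Conditions: Li, liquid NH3/THF, t-BuOH, −78 °C; then NH4Cl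
Reagents that add atoms: none
Why: Dissolving-metal reduction should give the thermodynamically preferred equatorial 3α-alcohol (hydride reagents would be steered by the syn-axial C5 methyl towards the axial alcohol), cleave the benzyl ether and leave the lithium carboxylate untouched.

Step 14
Reactants: 23 the triol acid
Product: 24 3α-hydroxy-8α,9α-(isopropylidenedioxy)-4β,5β-dimethyl-trans-decalin-7α-carboxylic acid (10α-H)
Conditions: 2,2-dimethoxypropane, PPTS, acetone, rt
Reagents that add atoms: 2,2-dimethoxypropane, COC(C)(C)OC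
Why: Acid-catalysed acetonide formation is selective for the cis-vicinal 8α,9α-diol and leaves the isolated C3 hydroxyl free.

Step 15
Reactants: 24 the acetonide hydroxy acid
Product: 25 1-[3α-hydroxy-8α,9α-(isopropylidenedioxy)-4β,5β-dimethyl-trans-decalin-7α-yl]ethanone (10α-H)
Conditions: MeLi (4 equiv), THF, 0 °C → rt; inverse quench into cold aq. NH4Cl
Reagents that add atoms: methyllithium, [Li]C
Why: Addition of methyllithium to the lithium carboxylate gives a dilithium gem-diolate that collapses to the methyl ketone only on work-up (the classical acid-to-methyl-ketone conversion), with C7 keeping its equatorial configuration.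

Step 16
Reactants: 25 the C7 methyl ketone
Product: 26 7α-isopropenyl-8α,9α-(isopropylidenedioxy)-4β,5β-dimethyl-trans-decalin-3α-ol (10α-H)
Conditions: Ph3PCH3Br, KOtBu, THF, 0 °C → rt
Reagents that add atoms: methyltriphenylphosphonium bromide, C[P+](c1ccccc1)(c1ccccc1)c1ccccc1.[Br-]
Why: Wittig methylenation converts the acetyl group into the isopropenyl group, with excess ylide also covering the free C3 hydroxyl.

Step 17
Reactants: 27 (S)-pent-1-yn-3-ol
Product: 28 (S)-tert-butyldimethyl(pent-1-yn-3-yloxy)silane
Conditions: TBSCl, imidazole, DMF, rt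
Reagents that add atoms: tert-butyldimethylsilyl chloride, CC(C)(C)[Si](C)(C)Cl
Why: Silylation of the propargylic alcohol with TBSCl/imidazole protects the carbinol without touching its stereocentre.

Step 18
Reactants: 28 the TBS ether of (S)-pent-1-yn-3-ol
Product: 29 (S)-4-(tert-butyldimethylsilyloxy)hex-2-ynoic acid
Conditions: n-BuLi, THF, −78 °C; CO2; then aq. HCl (pH 3)
Reagents that add atoms: carbon dioxide, O=C=O
Why: Deprotonation of the terminal alkyne and carboxylation of the lithium acetylide with CO2 gives the alkynoic acid.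

Step 19
Reactants: 26 the isopropenyl decalinol; 29 (S)-4-(tert-butyldimethylsilyloxy)hex-2-ynoic acid
Product: 30 3α-O-[(S)-4-(tert-butyldimethylsilyloxy)hex-2-ynoyl] derivative of 26
Conditions: DCC, DMAP (0.1 equiv), CH2Cl2, −20 → 0 °C
Reagents that add atoms: none
Why: Steglich esterification at low temperature acylates the only free hydroxyl (equatorial C3–OH) with retention at C3, and an alkynoic acid cannot isomerise the way a Z-enoic acid would.

Step 20
Reactants: 30 the silylated alkynoate
Product: 31 3α-O-[(S)-4-hydroxyhex-2-ynoyl] derivative of 26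
Conditions: HF·pyridine, pyridine, THF, 0 °C → rt
Reagents that add atoms: none
Why: Fluoride-mediated desilylation frees the propargylic alcohol without touching the acetonide, the ester or the isopropenyl group, and as an alkynoate the hydroxy ester cannot lactonise.

Step 21
Reactants: 31 the propargylic alcohol; 32 hex-2-ynoic acid
Product: 33 3α-O-[(S)-4-(hex-2-ynoyloxy)hex-2-ynoyl] derivative of 26
Conditions: DCC, DMAP (0.1 equiv), CH2Cl2, −20 → 0 °C
Reagents that add atoms: none
Why: A second Steglich esterification acylates the propargylic hydroxyl with retention of configuration.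

Step 22
Reactants: 33 the diyne diester
Product: 34 3α-O-[(S,Z)-4-((Z)-hex-2-enoyloxy)hex-2-enoyl] derivative of 26 (8,9-acetonide of the target)
Conditions: H2 (1 atm), Pd/CaCO3 poisoned with Pb(OAc)2, quinoline, EtOAc, rt, stopped after 2 equiv of H2
Reagents that add atoms: none
Why: Lindlar semi-hydrogenation adds hydrogen syn to both electron-poor alkynes to give the Z,Z-diene diester, the poisoned catalyst stopping at the alkene and sparing the hindered 1,1-disubstituted isopropenyl group.

Step 23
Reactants: 34 the acetonide of the target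
Product: 35 CNP0271544.1
Conditions: AcOH/H2O (4:1), 40 °C
Reagents that add atoms: none
Why: Mild acid hydrolysis of the acetonide should release the cis-8α,9α-diol without ester migration, ester cleavage or hydration of the isopropenyl group.

**Compound list**

1 | geranyl acetate | CC(C)=CCC/C(C)=C/COC(C)=O | starting material
2 | ozonide (1,2,4-trioxolane) at the former 6,7-alkene of 1, stereoisomer mixture | CC(=O)OC/C=C(C)/CCC1OOC(C)(C)O1 | intermediate
3 | (E)-6-acetoxy-4-methylhex-4-enal | CC(=O)OC/C=C(C)/CCC=O | intermediate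
4 | (E)-6-acetoxy-4-methylhex-4-enoic acid | CC(=O)OC/C=C(C)/CCC(=O)O | intermediate
5 | (R)-4-benzyloxazolidin-2-one | O=C1N[C@H](Cc2ccccc2)CO1 | starting material
6 | mixed anhydride of 4 with pivalic acid | CC(=O)OC/C=C(C)/CCC(=O)OC(=O)C(C)(C)C | intermediate
7 | (R)-4-benzyl-3-[(E)-6-acetoxy-4-methylhex-4-enoyl]oxazolidin-2-one | O=C1OC[C@@H](Cc2ccccc2)N1C(=O)CC/C(C)=C/COC(C)=O | intermediate
8 | 2,2-dimethoxyacetaldehyde | COC(OC)C=O | starting material
9 | dibutylboron Z-enolate of 7 | O=C1OC[C@@H](Cc2ccccc2)N1/C(OB(CCCC)CCCC)=C/C/C(C)=C/COC(C)=O | intermediate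
10 | (R)-3-[(2R,4E)-6-acetoxy-2-[(1R)-1-hydroxy-2,2-dimethoxyethyl]-4-methylhex-4-enoyl]-4-benzyloxazolidin-2-one | O=C1OC[C@@H](Cc2ccccc2)N1C(=O)[C@@H]([C@@H](O)C(OC)OC)C/C(C)=C/COC(C)=O | intermediate
11 | (R)-3-[(2R,4E)-6-acetoxy-2-[(1R)-1-(benzyloxy)-2,2-dimethoxyethyl]-4-methylhex-4-enoyl]-4-benzyloxazolidin-2-one | O=C1OC[C@@H](Cc2ccccc2)N1C(=O)[C@@H]([C@@H](OCc2ccccc2)C(OC)OC)C/C(C)=C/COC(C)=O | intermediate
12 | allyl (2R,4E)-2-[(1R)-1-(benzyloxy)-2,2-dimethoxyethyl]-6-hydroxy-4-methylhex-4-enoate | C=CCOC(=O)[C@@H]([C@@H](OCc1ccccc1)C(OC)OC)C/C(C)=C/CO | intermediate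
13 | allyl (2R,4E)-2-[(1R)-1-(benzyloxy)-2,2-dimethoxyethyl]-6-bromo-4-methylhex-4-enoate | C=CCOC(=O)[C@@H]([C@@H](OCc1ccccc1)C(OC)OC)C/C(C)=C/CBr | intermediate
14 | allyl acetoacetate | CC(=O)CC(=O)OCC=C | starting material
15 | dianion of allyl acetoacetate (sodium/lithium) | [CH2-]C(=O)[CH-]C(=O)OCC=C.[Na+].[Li+] | intermediate
16 | diallyl (2R,4E)-2-[(1R)-1-(benzyloxy)-2,2-dimethoxyethyl]-4-methyl-8-oxodec-4-enedioate | C=CCOC(=O)[C@@H]([C@@H](OCc1ccccc1)C(OC)OC)C/C(C)=C/CCC(=O)CC(=O)OCC=C | intermediate
17 | diallyl (2R,4E)-2-[(1R)-1-(benzyloxy)-2-oxoethyl]-4-methyl-8-oxodec-4-enedioate | C=CCOC(=O)[C@@H]([C@@H](OCc1ccccc1)C=O)C/C(C)=C/CCC(=O)CC(=O)OCC=C | intermediate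
18 | ring-B C5 tertiary carbocation (C9 oxygen on SnCl3, chloride counter-ion) | C=CCOC(=O)[C@@H]1C[C+](C)[C@@H](CCC(=O)CC(=O)OCC=C)[C@H](O[Sn](Cl)(Cl)Cl)[C@@H]1OCc1ccccc1.[Cl-] | intermediate
19 | diallyl 8α-benzyloxy-9α-hydroxy-5β-methyl-3-oxo-trans-decalin-4β,7α-dicarboxylate (10α-H) | C=CCOC(=O)[C@@H]1C[C@]2(C)[C@@H](C(=O)OCC=C)C(=O)CC[C@H]2[C@H](O)[C@@H]1OCc1ccccc1 | intermediate
20 | diallyl 8α-benzyloxy-9α-hydroxy-4α,5β-dimethyl-3-oxo-trans-decalin-4β,7α-dicarboxylate (10α-H) | C=CCOC(=O)[C@@H]1C[C@]2(C)[C@@](C)(C(=O)OCC=C)C(=O)CC[C@H]2[C@H](O)[C@@H]1OCc1ccccc1 | intermediate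
21 | 8α-benzyloxy-9α-hydroxy-4α,5β-dimethyl-3-oxo-trans-decalin-4β,7α-dicarboxylic acid | OC(=O)[C@@H]1C[C@]2(C)[C@@](C)(C(=O)O)C(=O)CC[C@H]2[C@H](O)[C@@H]1OCc1ccccc1 | intermediate
22 | 8α-benzyloxy-9α-hydroxy-4β,5β-dimethyl-3-oxo-trans-decalin-7α-carboxylic acid (10α-H) | OC(=O)[C@@H]1C[C@]2(C)[C@@H](C)C(=O)CC[C@H]2[C@H](O)[C@@H]1OCc1ccccc1 | intermediate
23 | 3α,8α,9α-trihydroxy-4β,5β-dimethyl-trans-decalin-7α-carboxylic acid (10α-H) | OC(=O)[C@@H]1C[C@]2(C)[C@@H](C)[C@H](O)CC[C@H]2[C@H](O)[C@@H]1O | intermediate
24 | 3α-hydroxy-8α,9α-(isopropylidenedioxy)-4β,5β-dimethyl-trans-decalin-7α-carboxylic acid | OC(=O)[C@@H]1C[C@]2(C)[C@@H](C)[C@H](O)CC[C@H]2[C@H](OC(C)(C)O3)[C@@H]13 | intermediate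
25 | 1-[3α-hydroxy-8α,9α-(isopropylidenedioxy)-4β,5β-dimethyl-trans-decalin-7α-yl]ethanone | CC(=O)[C@@H]1C[C@]2(C)[C@@H](C)[C@H](O)CC[C@H]2[C@H](OC(C)(C)O3)[C@@H]13 | intermediate
26 | 7α-isopropenyl-8α,9α-(isopropylidenedioxy)-4β,5β-dimethyl-trans-decalin-3α-ol | C=C(C)[C@@H]1C[C@]2(C)[C@@H](C)[C@H](O)CC[C@H]2[C@H](OC(C)(C)O3)[C@@H]13 | intermediate
27 | (S)-pent-1-yn-3-ol | C#C[C@H](CC)O | starting material
28 | (S)-tert-butyldimethyl(pent-1-yn-3-yloxy)silane | C#C[C@H](CC)O[Si](C)(C)C(C)(C)C | intermediate
29 | (S)-4-(tert-butyldimethylsilyloxy)hex-2-ynoic acid | OC(=O)C#C[C@H](CC)O[Si](C)(C)C(C)(C)C | intermediate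
30 | 3α-O-[(S)-4-(tert-butyldimethylsilyloxy)hex-2-ynoyl] derivative of 26 | C=C(C)[C@@H]1C[C@]2(C)[C@@H](C)[C@H](OC(=O)C#C[C@H](CC)O[Si](C)(C)C(C)(C)C)CC[C@H]2[C@H](OC(C)(C)O3)[C@@H]13 | intermediate
31 | 3α-O-[(S)-4-hydroxyhex-2-ynoyl] derivative of 26 | C=C(C)[C@@H]1C[C@]2(C)[C@@H](C)[C@H](OC(=O)C#C[C@H](CC)O)CC[C@H]2[C@H](OC(C)(C)O3)[C@@H]13 | intermediate
32 | hex-2-ynoic acid | CCCC#CC(=O)O | starting material
33 | 3α-O-[(S)-4-(hex-2-ynoyloxy)hex-2-ynoyl] derivative of 26 | C=C(C)[C@@H]1C[C@]2(C)[C@@H](C)[C@H](OC(=O)C#C[C@H](CC)OC(=O)C#CCCC)CC[C@H]2[C@H](OC(C)(C)O3)[C@@H]13 | intermediate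
34 | 8α,9α-O-isopropylidene derivative of the target | C=C(C)[C@@H]1C[C@]2(C)[C@@H](C)[C@H](OC(=O)/C=C\[C@H](CC)OC(=O)/C=C\CCC)CC[C@H]2[C@H](OC(C)(C)O3)[C@@H]13 | intermediate
35 | CNP0271544.1: 7α-isopropenyl-4β,5β-dimethyl-trans-decalin-3α,8α,9α-triol 3-[(S,Z)-4-((Z)-hex-2-enoyloxy)hex-2-enoate] | C=C(C)[C@@H]1C[C@]2(C)[C@@H](C)[C@H](OC(=O)/C=C\[C@H](CC)OC(=O)/C=C\CCC)CC[C@H]2[C@H](O)[C@@H]1O | target

**Count and risks**

Total step count: 23. Longest linear sequence: 21 steps (steps 1–16 and 19–23); steps 17 and 18 form a two-step side branch.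

The three steps most likely to fail:

Step 10 (Proposed new method). The cascade may stop after ring B, by proton loss from the C5 cation or by O-alkylation of the enol, or ring A may close alone after protonation of the alkene by adventitious acid.

Step 11. C4 lies between the ketone and the quaternary C5, so methylation may be slow or may go to oxygen. The fallback brings C15 in before the ring closure; it sets out from 13 and 14 and returns at 20. Methylation of 14 (MeI, K2CO3, acetone) gives allyl 2-methylacetoacetate F1. Its dianion (NaH, then n-BuLi) is alkylated with 13 as in step 8 to give the C4-methyl analogue of 16, diallyl (2R,4E)-2-[(1R)-1-(benzyloxy)-2,2-dimethoxyethyl]-4,9-dimethyl-8-oxodec-4-enedioate (epimers at the methyl-bearing carbon) F2. Hydrolysis as in step 9 gives the corresponding aldehyde F3, and SnCl4 as in step 10 closes both rings. The chelated enol geometry places the ester equatorial and the methyl axial at C4, which is compound 20. The price is a more congested C4–C5 bond formation in the ring closure.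

Step 15. Methyllithium may add twice on quench to give the tertiary alcohol, may deprotonate C7 with loss of the C8 acetonide oxygen, or the polylithiated salt may be too insoluble to react cleanly. The fallback goes through an activated amide; it sets out from 24 and returns at 25. Coupling of 24 with MeNHOMe·HCl (EDC·HCl, HOBt, i-Pr2NEt, CH2Cl2) gives the N-methoxy-N-methylamide of 24 F4, and MeMgBr (3 equiv, THF, 0 °C) converts it into 25 through the stable chelated adduct, which cannot add a second time.

Further compounds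
F1 | step 11 | allyl 2-methylacetoacetate (racemic) | CC(=O)C(C)C(=O)OCC=C
F2 | step 11 | diallyl (2R,4E)-2-[(1R)-1-(benzyloxy)-2,2-dimethoxyethyl]-4,9-dimethyl-8-oxodec-4-enedioate (epimers at the methyl-bearing carbon next to the ketone) | C=CCOC(=O)[C@@H]([C@@H](OCc1ccccc1)C(OC)OC)C/C(C)=C/CCC(=O)C(C)C(=O)OCC=C
F3 | step 11 | diallyl (2R,4E)-2-[(1R)-1-(benzyloxy)-2-oxoethyl]-4,9-dimethyl-8-oxodec-4-enedioate (epimers at the methyl-bearing carbon next to the ketone) | C=CCOC(=O)[C@@H]([C@@H](OCc1ccccc1)C=O)C/C(C)=C/CCC(=O)C(C)C(=O)OCC=C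
F4 | step 15 | N-methoxy-N-methylamide of 24 | CON(C)C(=O)[C@@H]1C[C@]2(C)[C@@H](C)[C@H](O)CC[C@H]2[C@H](OC(C)(C)O3)[C@@H]13
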